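**Retrosynthetic overview**
- Target ⇒ fluoride removal of O‑TBDPS and N‑SEM from the fully protected 2‑acyl‑5‑(silyloxymethyl)pyrrole ketone.
- That ketone ⇒ loss of isobutene and CO2 from a β‑keto tert‑butyl ester, which comes from the key crossed Claisen condensation (C1–C2 bond of the acyl chain) between the lithium enolate of tert‑butyl 16‑methylheptadecanoate and a protected methyl pyrrole‑2‑carboxylate.
- Iso‑branched ester ⇒ Cu‑catalysed coupling of iPrMgCl with tert‑butyl 15‑bromopentadecanoate ⇒ ω‑pentadecalactone (HBr ring opening).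
- Pyrrole ester ⇒ methyl 1H‑pyrrole‑2‑carboxylate by C5 Vilsmeier formylation, NaBH4 reduction, O‑silylation, N‑SEM protection.
- No ring is formed: the pyrrole is bought intact, and the only ring event is opening of the macrolactone.

Assumption: the target has no stereocentre, so "single enantiomer" is taken as the achiral compound itself; the one stereocentre made on the way (C‑2 of β‑keto ester 13) is racemic and is erased in step 9.

**Route**

Step 1
Reactants: 1 ω‑pentadecalactone (oxacyclohexadecan‑2‑one)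
Product: 2 15‑bromopentadecanoic acid
Conditions: 33% HBr in AcOH, conc. H2SO4 (cat.), rt → 70 °C
Reagents that add atoms: hydrogen bromide, Br
Why: Acid‑promoted ring opening of the lactone with bromide displacing at the O–CH2 carbon (SN2) gives the ω‑bromo acid with no by‑product.

Step 2
Reactants: 2 15‑bromopentadecanoic acid
Product: 3 tert‑butyl 15‑bromopentadecanoate
Conditions: tert‑butyl 2,2,2‑trichloroacetimidate (2 equiv), BF3·OEt2 (cat.), CH2Cl2/cyclohexane, rt
Reagents that add atoms: tert‑butyl 2,2,2‑trichloroacetimidate, CC(C)(C)OC(=N)C(Cl)(Cl)Cl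
Why: Acid‑catalysed imidate esterification (tert‑butyl cation transfer) is mild and leaves the primary bromide untouched.

Step 3
Reactants: 3 tert‑butyl 15‑bromopentadecanoate
Product: 4 tert‑butyl 16‑methylheptadecanoate
Conditions: iPrMgCl (1.4 equiv, slow addition), Li2CuCl4 (3 mol %), NMP (4 equiv), THF, 0 °C → rt
Reagents that add atoms: isopropylmagnesium chloride, CC(C)[Mg]Cl
Why: Kochi‑type Cu‑catalysed sp3–sp3 Grignard cross‑coupling (NMP variant) works with secondary Grignards and primary bromides, and the tert‑butyl ester is inert to the Grignard at 0 °C.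

Step 4
Reactants: 5 methyl 1H‑pyrrole‑2‑carboxylate
Product: 7 methyl 5‑formyl‑1H‑pyrrole‑2‑carboxylate, via pyrrolyl dimethyliminium chloride 6 (not isolated)
Conditions: POCl3, DMF, ClCH2CH2Cl, 0 °C → 80 °C; then H2O, 80 °C
Reagents that add atoms: N,N‑dimethylformamide, CN(C)C=O; water, O
Why: Vilsmeier–Haack formylation attacks the free α‑position (C5) of the 2‑ester preferentially; the minor 4‑formyl isomer is removed by crystallisation or chromatography.

Step 5
Reactants: 7 methyl 5‑formyl‑1H‑pyrrole‑2‑carboxylate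
Product: 8 methyl 5‑(hydroxymethyl)‑1H‑pyrrole‑2‑carboxylate
Conditions: NaBH4, MeOH, 0 °C
Reagents that add atoms: none
Why: Chemoselective borohydride reduction of the aldehyde; the pyrrole ester (a vinylogous carbamate) is not reduced.

Step 6
Reactants: 8 methyl 5‑(hydroxymethyl)‑1H‑pyrrole‑2‑carboxylate
Product: 9 methyl 5‑{[(tert‑butyldiphenylsilyl)oxy]methyl}‑1H‑pyrrole‑2‑carboxylate
Conditions: TBDPSCl, imidazole, DMF, rt
Reagents that add atoms: tert‑butyl(chloro)diphenylsilane, CC(C)(C)[Si](Cl)(c1ccccc1)c1ccccc1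
Why: Standard O‑silylation of the primary alcohol; the deactivated pyrrole NH does not react, and TBDPS is chosen for its stability to base and to the catalytic acid of step 9.

Step 7
Reactants: 9 methyl 5‑{[(tert‑butyldiphenylsilyl)oxy]methyl}‑1H‑pyrrole‑2‑carboxylate
Product: 11 methyl 5‑{[(tert‑butyldiphenylsilyl)oxy]methyl}‑1‑{[2‑(trimethylsilyl)ethoxy]methyl}‑1H‑pyrrole‑2‑carboxylate, via sodium pyrrolide 10 (not isolated)
Conditions: NaH, DMF, 0 °C; then SEMCl, 0 °C → rt
Reagents that add atoms: 2‑(trimethylsilyl)ethoxymethyl chloride, C[Si](C)(C)CCOCCl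
Why: N‑alkylation of the pyrrolide anion removes the acidic NH, which would otherwise quench the ester enolate and deactivate the ester in step 8.

Step 8
Reactants: 4 tert‑butyl 16‑methylheptadecanoate (2.2 equiv); 11 methyl 5‑{[(tert‑butyldiphenylsilyl)oxy]methyl}‑1‑{[2‑(trimethylsilyl)ethoxy]methyl}‑1H‑pyrrole‑2‑carboxylate (1.0 equiv)
Product: 13 tert‑butyl (2RS)‑2‑[(5‑{[(tert‑butyldiphenylsilyl)oxy]methyl}‑1‑{[2‑(trimethylsilyl)ethoxy]methyl}‑1H‑pyrrol‑2‑yl)carbonyl]‑16‑methylheptadecanoate, via lithium ester enolate 12 (not isolated)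
Conditions: LDA (2.2 equiv), THF, −78 °C, 1 h; then 11, −78 °C → rt; aq. NH4Cl
Reagents that add atoms: none
Why: Crossed Claisen condensation: the tert‑butyl ester enolate does not self‑condense and survives warming, the pyrrole ester cannot enolise, and deprotonation of the β‑keto ester by the second equivalent of enolate drives the reaction. The new C‑2 stereocentre is racemic and is removed in step 9; excess 4 is recovered.

Step 9
Reactants: 13 tert‑butyl (2RS)‑2‑[(5‑{[(tert‑butyldiphenylsilyl)oxy]methyl}‑1‑{[2‑(trimethylsilyl)ethoxy]methyl}‑1H‑pyrrol‑2‑yl)carbonyl]‑16‑methylheptadecanoate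
Product: 15 1‑(5‑{[(tert‑butyldiphenylsilyl)oxy]methyl}‑1‑{[2‑(trimethylsilyl)ethoxy]methyl}‑1H‑pyrrol‑2‑yl)‑16‑methylheptadecan‑1‑one, via β‑keto acid 14 (not isolated)
Conditions: TsOH·H2O (0.1 equiv), toluene, 80 °C
Reagents that add atoms: none
Why: Acid‑catalysed loss of isobutene from the tert‑butyl β‑keto ester and thermal decarboxylation of the β‑keto acid through a six‑membered transition state; TBDPS ether and N‑SEM tolerate catalytic acid in a non‑nucleophilic solvent.

Step 10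
Reactants: 15 1‑(5‑{[(tert‑butyldiphenylsilyl)oxy]methyl}‑1‑{[2‑(trimethylsilyl)ethoxy]methyl}‑1H‑pyrrol‑2‑yl)‑16‑methylheptadecan‑1‑one
Product: 17 1‑[5‑(hydroxymethyl)‑1H‑pyrrol‑2‑yl]‑16‑methylheptadecan‑1‑one, via N‑SEM alcohol 16 (not isolated)
Conditions: TBAF (6 equiv), THF, rt → 65 °C
Reagents that add atoms: none
Why: Fluoride desilylation cleaves the TBDPS ether at rt and, on heating, fragments the SEM group (Me3SiF, ethene, formaldehyde); the 2‑acylpyrrolide is a good leaving group for this.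

**Compound list**
1 | ω‑pentadecalactone (oxacyclohexadecan‑2‑one) | O=C1CCCCCCCCCCCCCCO1 | starting material
2 | 15‑bromopentadecanoic acid | OC(=O)CCCCCCCCCCCCCCBr | intermediate
3 | tert‑butyl 15‑bromopentadecanoate | CC(C)(C)OC(=O)CCCCCCCCCCCCCCBr | intermediate
4 | tert‑butyl 16‑methylheptadecanoate | CC(C)CCCCCCCCCCCCCCC(=O)OC(C)(C)C | intermediate
5 | methyl 1H‑pyrrole‑2‑carboxylate | COC(=O)c1ccc[nH]1 | starting material
6 | [5‑(methoxycarbonyl)‑1H‑pyrrol‑2‑yl]methylidene(dimethyl)iminium chloride | COC(=O)c1ccc(C=[N+](C)C)[nH]1.[Cl-] | intermediate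
7 | methyl 5‑formyl‑1H‑pyrrole‑2‑carboxylate | COC(=O)c1ccc(C=O)[nH]1 | intermediate
8 | methyl 5‑(hydroxymethyl)‑1H‑pyrrole‑2‑carboxylate | COC(=O)c1ccc(CO)[nH]1 | intermediate
9 | methyl 5‑{[(tert‑butyldiphenylsilyl)oxy]methyl}‑1H‑pyrrole‑2‑carboxylate | COC(=O)c1ccc(CO[Si](c2ccccc2)(c2ccccc2)C(C)(C)C)[nH]1 | intermediate
10 | sodium salt (N‑anion) of 9 | COC(=O)c1ccc(CO[Si](c2ccccc2)(c2ccccc2)C(C)(C)C)[n-]1.[Na+] | intermediate
11 | methyl 5‑{[(tert‑butyldiphenylsilyl)oxy]methyl}‑1‑{[2‑(trimethylsilyl)ethoxy]methyl}‑1H‑pyrrole‑2‑carboxylate | COC(=O)c1ccc(CO[Si](c2ccccc2)(c2ccccc2)C(C)(C)C)n1COCC[Si](C)(C)C | intermediate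
12 | lithium enolate of tert‑butyl 16‑methylheptadecanoate | CC(C)CCCCCCCCCCCCCC=C([O-])OC(C)(C)C.[Li+] | intermediate
13 | tert‑butyl (2RS)‑2‑[(5‑{[(tert‑butyldiphenylsilyl)oxy]methyl}‑1‑{[2‑(trimethylsilyl)ethoxy]methyl}‑1H‑pyrrol‑2‑yl)carbonyl]‑16‑methylheptadecanoate (racemic) | CC(C)CCCCCCCCCCCCCC(C(=O)OC(C)(C)C)C(=O)c1ccc(CO[Si](c2ccccc2)(c2ccccc2)C(C)(C)C)n1COCC[Si](C)(C)C | intermediate
14 | (2RS)‑2‑[(5‑{[(tert‑butyldiphenylsilyl)oxy]methyl}‑1‑{[2‑(trimethylsilyl)ethoxy]methyl}‑1H‑pyrrol‑2‑yl)carbonyl]‑16‑methylheptadecanoic acid | CC(C)CCCCCCCCCCCCCC(C(=O)O)C(=O)c1ccc(CO[Si](c2ccccc2)(c2ccccc2)C(C)(C)C)n1COCC[Si](C)(C)C | intermediate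
15 | 1‑(5‑{[(tert‑butyldiphenylsilyl)oxy]methyl}‑1‑{[2‑(trimethylsilyl)ethoxy]methyl}‑1H‑pyrrol‑2‑yl)‑16‑methylheptadecan‑1‑one | CC(C)CCCCCCCCCCCCCCC(=O)c1ccc(CO[Si](c2ccccc2)(c2ccccc2)C(C)(C)C)n1COCC[Si](C)(C)C | intermediate
16 | 1‑(5‑(hydroxymethyl)‑1‑{[2‑(trimethylsilyl)ethoxy]methyl}‑1H‑pyrrol‑2‑yl)‑16‑methylheptadecan‑1‑one | CC(C)CCCCCCCCCCCCCCC(=O)c1ccc(CO)n1COCC[Si](C)(C)C | intermediate
17 | 1‑[5‑(hydroxymethyl)‑1H‑pyrrol‑2‑yl]‑16‑methylheptadecan‑1‑one | CC(C)CCCCCCCCCCCCCCC(=O)c1ccc(CO)[nH]1 | target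

**Totals**
Total step count: 10. Longest linear sequence: 7 steps (steps 4–10, from methyl 1H‑pyrrole‑2‑carboxylate); the fatty‑ester branch (steps 1–3) joins at step 8.

**Three steps most likely to fail**

Step 8 (crossed Claisen). The pyrrole ester is an electron‑rich, hindered acyl acceptor and may react sluggishly with the α‑branched enolate. The fallback sets out from 11 and comes back at 13. Ester 11 is saponified (LiOH, THF/MeOH/H2O, 40 °C) to 5‑{[(tert‑butyldiphenylsilyl)oxy]methyl}‑1‑{[2‑(trimethylsilyl)ethoxy]methyl}‑1H‑pyrrole‑2‑carboxylic acid F1. This acid is activated with carbonyldiimidazole in THF to the acyl imidazolide (1H‑imidazol‑1‑yl)(5‑{[(tert‑butyldiphenylsilyl)oxy]methyl}‑1‑{[2‑(trimethylsilyl)ethoxy]methyl}‑1H‑pyrrol‑2‑yl)methanone F2. The imidazolide is added to lithium enolate 12 (2.2 equiv) at −78 °C, where Claisen‑type C‑acylation of the enolate by the much more reactive acyl donor gives 13.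

Step 9 (acidic loss of the tert‑butyl ester). Partial loss of TBDPS or SEM under acid is possible. The fallback sets out from 2 and comes back at 15, avoiding any tert‑butyl ester. Bromo acid 2 is coupled directly as its magnesium carboxylate with iPrMgCl (3 equiv, Li2CuCl4 cat., THF, −20 °C → rt) to give 16‑methylheptadecanoic acid F3. LDA (2.2 equiv per acid, THF/DMPU, 0 → 40 °C) converts it to the dilithium enediolate of 16‑methylheptadecanoic acid F4. This dianion is acylated by ester 11 in a Claisen‑type condensation; buffering the resulting β‑keto carboxylate to pH 4–5 (aq. citric acid) gives β‑keto acid 14, which loses CO2 at 40–50 °C to give 15 under nearly neutral conditions.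

Step 10 (fluoride removal of N‑SEM). SEM removal from nitrogen can stall or give formaldehyde adducts. The fallback sets out from 15 and comes back at 17, using Lewis‑acid cleavage instead of fluoride for the SEM group. BF3·OEt2 (CH2Cl2, 0 °C) converts 15 to the hemiaminal 1‑[5‑{[(tert‑butyldiphenylsilyl)oxy]methyl}‑1‑(hydroxymethyl)‑1H‑pyrrol‑2‑yl]‑16‑methylheptadecan‑1‑one F5. TBAF (THF, rt) then removes the TBDPS group and, being basic, expels formaldehyde from the N‑hydroxymethyl group to give 17 without heating.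

**Further compounds**
F1 | step 8 | 5‑{[(tert‑butyldiphenylsilyl)oxy]methyl}‑1‑{[2‑(trimethylsilyl)ethoxy]methyl}‑1H‑pyrrole‑2‑carboxylic acid | OC(=O)c1ccc(CO[Si](c2ccccc2)(c2ccccc2)C(C)(C)C)n1COCC[Si](C)(C)C
F2 | step 8 | (1H‑imidazol‑1‑yl)(5‑{[(tert‑butyldiphenylsilyl)oxy]methyl}‑1‑{[2‑(trimethylsilyl)ethoxy]methyl}‑1H‑pyrrol‑2‑yl)methanone | O=C(n1ccnc1)c1ccc(CO[Si](c2ccccc2)(c2ccccc2)C(C)(C)C)n1COCC[Si](C)(C)C
F3 | step 9 | 16‑methylheptadecanoic acid | CC(C)CCCCCCCCCCCCCCC(=O)O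
F4 | step 9 | dilithium enediolate of 16‑methylheptadecanoic acid | CC(C)CCCCCCCCCCCCCC=C([O-])[O-].[Li+].[Li+]
F5 | step 10 | 1‑[5‑{[(tert‑butyldiphenylsilyl)oxy]methyl}‑1‑(hydroxymethyl)‑1H‑pyrrol‑2‑yl]‑16‑methylheptadecan‑1‑one | CC(C)CCCCCCCCCCCCCCC(=O)c1ccc(CO[Si](c2ccccc2)(c2ccccc2)C(C)(C)C)n1CO
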